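**Strategy.** Everything rests on reading the 3(2H)-furanone (ring O–C10–C1–C2–C3) as the cyclodehydrated hydrate of a γ-hydroxy ynone, C10(OH)–C1≡C2–C3(=O), held inside the ten-membered carbocycle C1–C10. The key step hydrates that strained alkyne at C1 with a gold catalyst and lets the transannular C10 hydroxyl condense on C3: one operation installs the C1 carbonyl, forms the O–C3 bond and bridges the ring, on a precursor that already carries the cis-fused α-methylene lactone, the Z-C4=C5 alkene and all four stereocentres. That cyclodecynone arises from a proline aldol (C8), a chelation-controlled alkynylation (C10), a zinc Barbier lactonisation (C6, C7) and a Nozaki–Hiyama–Kishi ring closure (C3–C4).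

Key step: step 14

Remark: locants C1 to C15 are the germacrane positions of the target (C1 furanone C=O, C2 furanone CH, C3 furanone O-bearing carbon, C4=C5 ring alkene, C6 lactone O–CH, C7, C8 acyloxy CH, C9 CH2, C10 quaternary carbon, C11/C12/C13 lactone α-carbon, carbonyl and methylene, C14 methyl, C15 CH2OH); the target SMILES is read as 4Z,6S,7R,8R,10R, i.e. a cis-fused lactone.

**Route**

Step 1
Reactants: 1 acetone; 2 2,2-dimethoxyacetaldehyde
Product: 3 (R)-4-hydroxy-5,5-dimethoxypentan-2-one
Conditions: L-proline (30 mol%), acetone (solvent, large excess), 2 added as its 60% aqueous solution, rt, 24 h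
Reagents that add atoms: none
Why: Proline-catalysed direct asymmetric aldol reaction (enamine catalysis) of acetone with an activated α,α-dialkoxy aldehyde that does not self-condense; the hydrogen-bonded enamine transition state of L-proline delivers the nucleophile to the re face of the aldehyde and should set C8 as R.

Step 2
Reactants: 3 (R)-4-hydroxy-5,5-dimethoxypentan-2-one; 4 tert-butyldimethyl(prop-2-yn-1-yloxy)silane
Product: 5 (2R,4R)-7-[(tert-butyldimethylsilyl)oxy]-1,1-dimethoxy-4-methylhept-5-yne-2,4-diol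
Conditions: 4 (3.0 equiv), i-PrMgCl (2.9 equiv), THF, 0 °C, 1 h; then 3, −78 to −20 °C; aq. NH4Cl
Reagents that add atoms: none
Why: Chelation-controlled 1,2-addition of an alkynyl Grignard reagent to a β-hydroxy ketone: the magnesium alkoxide of C8 chelates the C10 carbonyl in a six-membered half-chair and the slim sp nucleophile attacks axially, which should set C10 as R (C8–O and C10–O anti along the chain that runs into the alkyne).

Step 3
Reactants: 5 the (2R,4R)-diol; 6 3-methylbutanoyl chloride
Product: 7 (2R,4R)-7-[(tert-butyldimethylsilyl)oxy]-4-hydroxy-1,1-dimethoxy-4-methylhept-5-yn-2-yl 3-methylbutanoate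
Conditions: 6 (1.1 equiv), pyridine, DMAP (5 mol%), CH2Cl2, −20 to 0 °C
Reagents that add atoms: none
Why: Chemoselective O-acylation under nucleophilic catalysis: only the secondary C8 hydroxyl reacts, the tertiary propargylic C10 hydroxyl being too hindered, and no stereocentre is touched.

Step 4
Reactants: 7 the C8 isovalerate dimethyl acetal
Product: 8 (2R,4R)-7-[(tert-butyldimethylsilyl)oxy]-4-methyl-1-oxo-4-[(triethylsilyl)oxy]hept-5-yn-2-yl 3-methylbutanoate
Conditions: Et3SiOTf (3.5 equiv), 2,4,6-collidine (5 equiv), CH2Cl2, 0 °C; then H2O, rt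
Reagents that add atoms: triethylsilyl trifluoromethanesulfonate CC[Si](CC)(CC)OS(=O)(=O)C(F)(F)F; water O
Why: Non-acidic acetal cleavage with silyl triflate and collidine (the dimethyl acetal becomes a collidinium N,O-acetal salt that water hydrolyses to the aldehyde) while the same reagent silylates the tertiary C10 hydroxyl, which must be capped so that it cannot form a lactol with the new C7 aldehyde; the TBS ether, the ester and C8 are not affected.

Step 5
Reactants: 8 the α-acyloxy aldehyde; 9 methyl acrylate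
Product: 10 methyl (3RS,4R,6R)-9-[(tert-butyldimethylsilyl)oxy]-3-hydroxy-6-methyl-4-[(3-methylbutanoyl)oxy]-2-methylidene-6-[(triethylsilyl)oxy]non-7-ynoate
Conditions: 9 (5 equiv, neat), DABCO (1.0 equiv), rt, 24–48 h; crude product taken on without delay
Reagents that add atoms: none
Why: Morita–Baylis–Hillman reaction of an electrophilic α-oxygenated aldehyde; the new carbinol centre C7 needs no control because it becomes sp2 in step 6, and the short contact time limits epimerisation at C8.

Step 6
Reactants: 10 the Baylis–Hillman alcohol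
Product: 11 methyl (2Z,4R,6R)-2-(bromomethyl)-9-[(tert-butyldimethylsilyl)oxy]-6-methyl-4-[(3-methylbutanoyl)oxy]-6-[(triethylsilyl)oxy]non-2-en-7-ynoate
Conditions: NBS (1.5 equiv), Me2S (1.8 equiv), CH2Cl2, 0 °C to rt
Reagents that add atoms: N-bromosuccinimide O=C1CCC(=O)N1Br
Why: Corey–Kim-type activation of the allylic alcohol and SN2′ displacement by bromide should give the thermodynamically preferred (Z)-2-(bromomethyl)enoate, with C8 trans to the ester; C8 and C10 are untouched.

Step 7
Reactants: 12 but-2-yne-1,4-diol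
Product: 13 4-[(tert-butyldiphenylsilyl)oxy]but-2-yn-1-ol
Conditions: 12 (3 equiv), TBDPSCl (1 equiv), imidazole (1.2 equiv), DMF, 0 °C
Reagents that add atoms: tert-butyl(chloro)diphenylsilane CC(C)(C)[Si](Cl)(c1ccccc1)c1ccccc1
Why: Statistical monosilylation of a symmetrical diol used in excess; the robust TBDPS group is chosen so that O15 stays protected through the acidic steps up to the key step.

Step 8
Reactants: 13 the mono-TBDPS butynediol
Product: 14 (2Z)-4-[(tert-butyldiphenylsilyl)oxy]-3-iodobut-2-en-1-ol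
Conditions: NaAlH2(OCH2CH2OMe)2 (1.6 equiv), THF, 0 °C; then I2 (2 equiv), −78 to 0 °C
Reagents that add atoms: iodine II
Why: Hydroxyl-directed trans-hydroalumination of the propargylic alcohol followed by iododealumination with retention puts hydrogen on C5 and iodine on C4 cis to C6, which fixes the later 4Z geometry.

Step 9
Reactants: 14 the (Z)-iodo allylic alcohol
Product: 15 (2Z)-4-[(tert-butyldiphenylsilyl)oxy]-3-iodobut-2-enal
Conditions: MnO2 (20 equiv), CH2Cl2, rt, dark
Reagents that add atoms: none
Why: Allylic oxidation with MnO2 under neutral heterogeneous conditions, which should keep the Z geometry of the β-iodo enal.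

Step 10
Reactants: 11 the (Z)-allyl bromide; 15 the (Z)-iodo enal
Product: 18 iodo lactone diol (cis-fused α-methylene lactone; C3–OH and C10–OH free; C15–OTBDPS), via Barbier hydroxy ester 16 (not isolated), via bis-silylated lactone 17 (not isolated)
Conditions: Zn dust (5 equiv), THF/sat. aq. NH4Cl (4:1), 0 °C to rt; extractive work-up; then TsOH·H2O (0.3 equiv), MeOH, rt
Reagents that add atoms: none
Why: Zinc Barbier 2-(alkoxycarbonyl)allylation followed by acid lactonisation: the Z bromide should react through a chair-like six-membered zinc transition state to give the 6,7-syn adduct (hence the cis-fused lactone), C7 being set relative to C8 by attack of the aldehyde anti to the C9 chain with H8 eclipsing C7=C11 (allylic 1,3-strain), and TsOH in methanol then closes the lactone and removes the TBS and TES groups while the TBDPS ether stays.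

Step 11
Reactants: 18 the iodo lactone diol
Product: 19 iodo lactone ynal (C3 aldehyde)
Conditions: MnO2 (15 equiv), CH2Cl2, rt
Reagents that add atoms: none
Why: Chemoselective MnO2 oxidation of the primary propargylic alcohol to the ynal; the tertiary C10 hydroxyl cannot be oxidised.

Step 12
Reactants: 19 the iodo lactone ynal
Product: 20 ten-membered enynediol (C3 epimers)
Conditions: CrCl2 (10 equiv), NiCl2 (10 mol%), DMSO/THF (3:1), syringe-pump addition to 2 mM, rt
Reagents that add atoms: none
Why: Intramolecular Nozaki–Hiyama–Kishi reaction: zerovalent nickel inserts into the C4–I bond with retention of the Z geometry, transmetallation gives the vinylchromium species, and this adds to the ynal under high dilution to close the ten-membered carbocycle; the new C3 carbinol forms as a mixture that step 13 converges.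

Step 13
Reactants: 20 the ten-membered enynediol
Product: 21 cyclodecynone (C3 ketone, C10–OH free)
Conditions: MnO2 (20 equiv), CH2Cl2, 0 °C to rt; used directly
Reagents that add atoms: none
Why: MnO2 oxidation of the doubly activated (allylic and propargylic) secondary alcohol under neutral conditions; both C3 epimers give the same ynone and the tertiary C10 hydroxyl is inert.

Step 14
Reactants: 21 the cyclodecynone
Product: 24 15-O-TBDPS furanoheliangolide, via hydroxy diketone 22 (not isolated), via hemiketal 23 (not isolated)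
Conditions: Ph3PAuNTf2 (5 mol%), H2O (5 equiv), 1,4-dioxane, 40 °C; then PPTS (10 mol%), 40 °C
Reagents that add atoms: water O
Why: The cationic monovalent gold complex π-activates the bent C1≡C2 bond of the cross-conjugated ynone and water adds at C1, the β-carbon of the C3 ketone, to give the 10-hydroxy-1,3-dione 22; the tertiary C10 hydroxyl then attacks the C3 carbonyl and hemiketal 23 loses water to the vinylogous ester, so the carbonyl is transposed from C3 to C1. The closest known reaction type is the hydration–cyclodehydration of γ-hydroxy-α,β-acetylenic ketones to 3(2H)-furanones (classically with acid, mercury salts or secondary amines), run here with a gold π-acid and transannularly. The only ring closed is the furanone O–C10–C1–C2–C3, by 5-exo-trig addition of O10 to C3=O followed by dehydration, which turns the monocyclic cyclodecynone into the 11-oxabicyclo[6.2.1]undecane core. No stereocentre is created: C10 is quaternary and cannot epimerise, and C6, C7 and C8 are not enolised under these neutral to weakly acidic conditions. The step needs hydration at C1 and not C2, and chemoselectivity over the α-methylene lactone and the C5 enone position: the polarisation of the ynone and the affinity of gold for the strained alkyne direct water to C1, only O10 sits 1,4 to C3, and the bulky silyl ether keeps O15 from adding to C1. Release of the alkyne strain of the ten-membered ring adds driving force.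

Step 15
Reactants: 24 the 15-O-TBDPS furanoheliangolide
Product: 25 target CNP0171896.2
Conditions: HF·pyridine, pyridine, THF, 0 °C to rt
Reagents that add atoms: none
Why: Fluoride-mediated cleavage of the primary silyl ether under buffered, non-basic conditions that should spare the α-methylene lactone, the isovalerate and the furanone.

**Compound list**

1 | acetone | CC(C)=O | starting material
2 | 2,2-dimethoxyacetaldehyde | COC(OC)C=O | starting material
3 | (R)-4-hydroxy-5,5-dimethoxypentan-2-one | CC(=O)C[C@@H](O)C(OC)OC | intermediate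
4 | tert-butyldimethyl(prop-2-yn-1-yloxy)silane | C#CCO[Si](C)(C)C(C)(C)C | starting material
5 | (2R,4R)-7-[(tert-butyldimethylsilyl)oxy]-1,1-dimethoxy-4-methylhept-5-yne-2,4-diol | COC(OC)[C@H](O)C[C@@](C)(O)C#CCO[Si](C)(C)C(C)(C)C | intermediate
6 | 3-methylbutanoyl chloride | CC(C)CC(=O)Cl | starting material
7 | (2R,4R)-7-[(tert-butyldimethylsilyl)oxy]-4-hydroxy-1,1-dimethoxy-4-methylhept-5-yn-2-yl 3-methylbutanoate | COC(OC)[C@H](OC(=O)CC(C)C)C[C@@](C)(O)C#CCO[Si](C)(C)C(C)(C)C | intermediate
8 | (2R,4R)-7-[(tert-butyldimethylsilyl)oxy]-4-methyl-1-oxo-4-[(triethylsilyl)oxy]hept-5-yn-2-yl 3-methylbutanoate | O=C[C@H](OC(=O)CC(C)C)C[C@@](C)(O[Si](CC)(CC)CC)C#CCO[Si](C)(C)C(C)(C)C | intermediate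
9 | methyl acrylate | C=CC(=O)OC | starting material
10 | methyl (3RS,4R,6R)-9-[(tert-butyldimethylsilyl)oxy]-3-hydroxy-6-methyl-4-[(3-methylbutanoyl)oxy]-2-methylidene-6-[(triethylsilyl)oxy]non-7-ynoate | C=C(C(=O)OC)C(O)[C@H](OC(=O)CC(C)C)C[C@@](C)(O[Si](CC)(CC)CC)C#CCO[Si](C)(C)C(C)(C)C | intermediate
11 | methyl (2Z,4R,6R)-2-(bromomethyl)-9-[(tert-butyldimethylsilyl)oxy]-6-methyl-4-[(3-methylbutanoyl)oxy]-6-[(triethylsilyl)oxy]non-2-en-7-ynoate | COC(=O)/C(CBr)=C/[C@H](OC(=O)CC(C)C)C[C@@](C)(O[Si](CC)(CC)CC)C#CCO[Si](C)(C)C(C)(C)C | intermediate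
12 | but-2-yne-1,4-diol | OCC#CCO | starting material
13 | 4-[(tert-butyldiphenylsilyl)oxy]but-2-yn-1-ol | OCC#CCO[Si](c1ccccc1)(c1ccccc1)C(C)(C)C | intermediate
14 | (2Z)-4-[(tert-butyldiphenylsilyl)oxy]-3-iodobut-2-en-1-ol | OC/C=C(\I)CO[Si](c1ccccc1)(c1ccccc1)C(C)(C)C | intermediate
15 | (2Z)-4-[(tert-butyldiphenylsilyl)oxy]-3-iodobut-2-enal | O=C/C=C(\I)CO[Si](c1ccccc1)(c1ccccc1)C(C)(C)C | intermediate
16 | methyl (3S,4R,6R)-3-[(1R,2Z)-4-[(tert-butyldiphenylsilyl)oxy]-1-hydroxy-3-iodobut-2-en-1-yl]-9-[(tert-butyldimethylsilyl)oxy]-6-methyl-4-[(3-methylbutanoyl)oxy]-2-methylidene-6-[(triethylsilyl)oxy]non-7-ynoate (Barbier hydroxy ester) | C=C(C(=O)OC)[C@@H]([C@@H](O)/C=C(\I)CO[Si](c1ccccc1)(c1ccccc1)C(C)(C)C)[C@H](OC(=O)CC(C)C)C[C@@](C)(O[Si](CC)(CC)CC)C#CCO[Si](C)(C)C(C)(C)C | intermediate (not isolated)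
17 | (1R,3R)-1-[(2R,3R)-2-[(1Z)-3-[(tert-butyldiphenylsilyl)oxy]-2-iodoprop-1-en-1-yl]-4-methylidene-5-oxooxolan-3-yl]-6-[(tert-butyldimethylsilyl)oxy]-3-methyl-3-[(triethylsilyl)oxy]hex-4-yn-1-yl 3-methylbutanoate (bis-silylated lactone) | C=C1C(=O)O[C@@H](/C=C(\I)CO[Si](c2ccccc2)(c2ccccc2)C(C)(C)C)[C@H]1[C@H](OC(=O)CC(C)C)C[C@@](C)(O[Si](CC)(CC)CC)C#CCO[Si](C)(C)C(C)(C)C | intermediate (not isolated)
18 | (1R,3R)-1-[(2R,3R)-2-[(1Z)-3-[(tert-butyldiphenylsilyl)oxy]-2-iodoprop-1-en-1-yl]-4-methylidene-5-oxooxolan-3-yl]-3,6-dihydroxy-3-methylhex-4-yn-1-yl 3-methylbutanoate (iodo lactone diol) | C=C1C(=O)O[C@@H](/C=C(\I)CO[Si](c2ccccc2)(c2ccccc2)C(C)(C)C)[C@H]1[C@H](OC(=O)CC(C)C)C[C@@](C)(O)C#CCO | intermediate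
19 | (1R,3R)-1-[(2R,3R)-2-[(1Z)-3-[(tert-butyldiphenylsilyl)oxy]-2-iodoprop-1-en-1-yl]-4-methylidene-5-oxooxolan-3-yl]-3-hydroxy-3-methyl-6-oxohex-4-yn-1-yl 3-methylbutanoate (iodo lactone ynal) | C=C1C(=O)O[C@@H](/C=C(\I)CO[Si](c2ccccc2)(c2ccccc2)C(C)(C)C)[C@H]1[C@H](OC(=O)CC(C)C)C[C@@](C)(O)C#CC=O | intermediate
20 | (4Z,6S,7R,8R,10R)-15-[(tert-butyldiphenylsilyl)oxy]-3,10-dihydroxy-8-[(3-methylbutanoyl)oxy]germacra-4,11(13)-dien-1-yn-12,6-olide, both C3 epimers | C=C1C(=O)O[C@H]2/C=C(/CO[Si](c4ccccc4)(c4ccccc4)C(C)(C)C)C(O)C#C[C@](C)(O)C[C@@H](OC(=O)CC(C)C)[C@@H]12 | intermediate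
21 | (4Z,6S,7R,8R,10R)-15-[(tert-butyldiphenylsilyl)oxy]-10-hydroxy-8-[(3-methylbutanoyl)oxy]-3-oxogermacra-4,11(13)-dien-1-yn-12,6-olide | C=C1C(=O)O[C@H]2/C=C(/CO[Si](c4ccccc4)(c4ccccc4)C(C)(C)C)C(=O)C#C[C@](C)(O)C[C@@H](OC(=O)CC(C)C)[C@@H]12 | intermediate
22 | (4Z,6S,7R,8R,10R)-15-[(tert-butyldiphenylsilyl)oxy]-10-hydroxy-8-[(3-methylbutanoyl)oxy]-1,3-dioxogermacra-4,11(13)-dien-12,6-olide | C=C1C(=O)O[C@H]2/C=C(/CO[Si](c4ccccc4)(c4ccccc4)C(C)(C)C)C(=O)CC(=O)[C@](C)(O)C[C@@H](OC(=O)CC(C)C)[C@@H]12 | intermediate (not isolated)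
23 | (4Z,6S,7R,8R,10R)-15-[(tert-butyldiphenylsilyl)oxy]-3,10-epoxy-3-hydroxy-8-[(3-methylbutanoyl)oxy]-1-oxogermacra-4,11(13)-dien-12,6-olide, C3 configuration not defined | C=C1C(=O)O[C@H]2/C=C(/CO[Si](c4ccccc4)(c4ccccc4)C(C)(C)C)C3(O)CC(=O)[C@@](C)(C[C@@H](OC(=O)CC(C)C)[C@@H]12)O3 | intermediate (not isolated)
24 | (4Z,6S,7R,8R,10R)-15-[(tert-butyldiphenylsilyl)oxy]-3,10-epoxy-8-[(3-methylbutanoyl)oxy]-1-oxogermacra-2,4,11(13)-trien-12,6-olide | C=C1C(=O)O[C@H]2/C=C(/CO[Si](c4ccccc4)(c4ccccc4)C(C)(C)C)C3=CC(=O)[C@@](C)(C[C@@H](OC(=O)CC(C)C)[C@@H]12)O3 | intermediate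
25 | (4Z,6S,7R,8R,10R)-3,10-epoxy-15-hydroxy-8-[(3-methylbutanoyl)oxy]-1-oxogermacra-2,4,11(13)-trien-12,6-olide (CNP0171896.2) | C=C1C(=O)O[C@H]2/C=C(/CO)C3=CC(=O)[C@@](C)(C[C@@H](OC(=O)CC(C)C)[C@@H]12)O3 | target

**Step count and risks**

Total step count: 15. Longest linear sequence: 12 (steps 1–6 and 10–15).

Steps most likely to fail:

1. Step 12 (ring closure to the ten-membered enynol). Intermolecular coupling and reduction or decomposition of the ynal by divalent chromium may outrun the slow closure of a ring that has to accommodate a linear C10–C1≡C2–C3 unit. The fallback sets out from 19 and comes back at 21. Pinnick oxidation (NaClO2, NaH2PO4, 2-methylbut-2-ene, t-BuOH/H2O) should give the alkynoic acid F1. Protodecarboxylation (CuCl 10 mol%, Et3N, MeCN, 60 °C) should give the terminal alkyne F2. A carbonylative Sonogashira macrocyclisation (PdCl2(PPh3)2, CuI, CO 1 atm, Et3N, THF, high dilution) then joins C2 and C4 through a CO-derived C3 and should give ynone 21 directly, so step 13 is not needed. The CO-free coupling would give a nine-membered enyne and is disfavoured by strain.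

2. Step 14 (key step). Water may add unselectively, or the cross-conjugated ynone may be consumed by oligomerisation or stray conjugate addition before the transannular condensation occurs. The fallback sets out from 21 and comes back at 24. One equivalent of diethylamine (THF, −20 °C) should add to C1 of the strained ynone far faster than to the methylene lactone and give the enaminone F3. Aqueous acetic acid (THF, rt) then hydrolyses the vinylogous amide, and the released 10-hydroxy-1,3-dione cyclodehydrates to 24 (the amine-adduct variant of the same furanone synthesis, run stepwise and without a metal).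

3. Step 10 (Barbier coupling). Facial selectivity at C7 relative to C8 may be poor, and syn/anti control may leak through open zinc transition states, giving diastereomeric lactones. The fallback sets out from 11 and comes back at 16. Miyaura-type borylation (B2pin2, Pd2(dba)3 2.5 mol%, DMSO, 50 °C) should give the allylboronate F4. Its allylboration of 15, catalysed by a chiral BINOL-derived phosphoric acid (5 mol%, toluene, −30 °C), proceeds through a closed chair transition state, so the adduct is syn and the catalyst chooses the aldehyde face and with it C6 and C7. Hydrolysis of the borate gives 16, which is carried on with TsOH/MeOH as in step 10.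

Further compounds
F1 | step 12 | (4R,6R)-6-[(2R,3R)-2-[(1Z)-3-[(tert-butyldiphenylsilyl)oxy]-2-iodoprop-1-en-1-yl]-4-methylidene-5-oxooxolan-3-yl]-4-hydroxy-4-methyl-6-[(3-methylbutanoyl)oxy]hex-2-ynoic acid | C=C1C(=O)O[C@@H](/C=C(\I)CO[Si](c2ccccc2)(c2ccccc2)C(C)(C)C)[C@H]1[C@H](OC(=O)CC(C)C)C[C@@](C)(O)C#CC(=O)O
F2 | step 12 | (1R,3R)-1-[(2R,3R)-2-[(1Z)-3-[(tert-butyldiphenylsilyl)oxy]-2-iodoprop-1-en-1-yl]-4-methylidene-5-oxooxolan-3-yl]-3-hydroxy-3-methylpent-4-yn-1-yl 3-methylbutanoate | C=C1C(=O)O[C@@H](/C=C(\I)CO[Si](c2ccccc2)(c2ccccc2)C(C)(C)C)[C@H]1[C@H](OC(=O)CC(C)C)C[C@@](C)(O)C#C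
F3 | step 14 | (4Z,6S,7R,8R,10R)-15-[(tert-butyldiphenylsilyl)oxy]-1-(diethylamino)-10-hydroxy-8-[(3-methylbutanoyl)oxy]-3-oxogermacra-1,4,11(13)-trien-12,6-olide | C=C1C(=O)O[C@H]2/C=C(/CO[Si](c4ccccc4)(c4ccccc4)C(C)(C)C)C(=O)C=C(N(CC)CC)[C@](C)(O)C[C@@H](OC(=O)CC(C)C)[C@@H]12
F4 | step 10 | methyl (2E,4R,6R)-9-[(tert-butyldimethylsilyl)oxy]-6-methyl-4-[(3-methylbutanoyl)oxy]-2-[(4,4,5,5-tetramethyl-1,3,2-dioxaborolan-2-yl)methyl]-6-[(triethylsilyl)oxy]non-2-en-7-ynoate | COC(=O)/C(CB1OC(C)(C)C(C)(C)O1)=C/[C@H](OC(=O)CC(C)C)C[C@@](C)(O[Si](CC)(CC)CC)C#CCO[Si](C)(C)C(C)(C)C
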